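A litre of this flask holds 0.880 M of partner against 0.800 M of substrate of both hands, and the question is where that partner goes.

| flask | left-handed substrate | right-handed substrate | partner | remark | time |
|---|---|---|---|---|---|
| Monday's | 0.27 M | 0.27 M | 0.88 M | run made earlier |  |
| Wednesday's | 0.60 M | 0.60 M | 0.88 M | run made earlier |  |
| flask | 0.40 M | 0.40 M | 0.880 M |  | 5.0 h |

- Monday's (time / h: left-handed product / %, right-handed product / %, right-handed substrate / %): 1.33: 65.9, 28.2, 3.2; 2.50: 67.9, 29.1, 1.8; 4.00: 67.9, 28.0, 1.4; 5.00: 68.5, 27.6, 1.6
- Wednesday's (time / h: left-handed product / %, right-handed product / %, right-handed substrate / %): 1.33: 51.7, 14.4, 14.0; 2.50: 52.6, 13.9, 14.0; 4.00: 52.0, 14.4, 13.4; 5.00: 51.6, 14.2, 13.9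

(standard deviation of a reading: 0.5 percentage points)

- partner is single-handed; left-handed substrate and right-handed substrate are mirror images of each other, charged as a racemate, each of them at the stated concentration
- on the list of suspects stand: partner + left-handed substrate -> left-handed product; partner + right-handed substrate -> right-handed product; left-handed substrate <-> achiral form; right-handed substrate <-> achiral form; partner -> decomposed reagent
- the reaction counts as stopped when no species that holds the left-handed substrate and right-handed substrate together changes by six tenths of a point or more over the second half of the time
- the handed part of partner does not stay in what it makes, so the products of the two hands are mirror images too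

* which holds at 5.0 h: what has brought the reaction to rest, or that it has not come to rest (all of the left-handed substrate has reacted / forward and back rates have come level / the partner has run out first / it is still moving)
* how much left-handed product there is at 5.0 h, in percent of the left-handed substrate and right-handed substrate together charged
* how much right-handed product there is at 5.0 h, in percent of the left-handed substrate and right-handed substrate together charged
* how much right-handed substrate there is at 5.0 h, in percent of the left-handed substrate and right-handed substrate together charged
* amount of left-handed product if the flask were left three thousand times as long, in percent of the left-handed substrate and right-handed substrate together charged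

First I take coupling by itself. The partner charged is more than the substrate, so this picture promises 100% conversion, split 50% to each hand. But Wednesday's run stands still from 1.33 h with 65.8% in products, which is 0.790 M of coupled partner out of 0.88 M. So I add the suspected decomposition of the partner.

Let U be the substrate pool still uncoupled (both hands and the achiral form), C its charge, B the partner charge, and κ the decomposition constant over a mean coupling constant. Both rates carry the partner's concentration, so their ratio contains neither partner nor time: each unit coupled costs one plus κ/U of partner. Integrated until the partner reaches zero, this gives B = C − U + κ ln(C/U). Monday's last readings give 0.111 M and Wednesday's 0.0843 M, so I carry their mean, 0.0978 M, as the decomposition ratio κ. For this flask, solving the balance leaves U/C = 14.0%.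

Last comes the achiral form, which lets the left-handed substrate draw on the right-handed stock. It moves the split, and U counts it, so the balance keeps its shape; but by feeding the left-handed substrate it also shifts the mean coupling constant, so κ is a working figure read off the runs and not a constant of any one step. The left-handed share of product reads 71.3% on Monday and 78.4% on Wednesday, and between the charges it gives 74.1% here. So I commit to the partner as limiting reagent, with 63.7% left-handed product, 22.3% right-handed product and 5.70% right-handed substrate.

The forecast says the partner has run out first, with 62.7%, 23.5%, 5.6% and, later, 62.7%: “With partner dead, waiting longer changes nothing”. My left-handed product stands 1 percentage point above its figure.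

The flask gives the partner has run out first, with 0% of the partner's charge left at 5.00 h, and 63.9%, 22.1%, 5.60%, and 63.9% after the long wait.

    partner + left-handed substrate → left-handed product (k = 0.637 /M/min)
    partner + right-handed substrate → right-handed product (k = 0.0769 /M/min)
    left-handed substrate ⇌ achiral form (K = 0.500, k = 0.0479 /min)
    right-handed substrate ⇌ achiral form (K = 0.500, k = 0.0479 /min)
    partner → decomposed reagent (k = 0.0167 /min)

Decomposition is what holds this flask short: taken away, conversion counted as loss of the two substrates rises from 88.8% to 99.9%. On the result, κ prices that loss at 0.192 M, and the flask holds 0.192 M of decomposed reagent. For the neighbour charged with 0.22 M of partner, the same balance puts 24.1% of the substrate into products, and that flask holds 25.4%.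

The runs come from a simulation on assumed constants; scatter was added.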